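**Strategy.** Everything rests on cutting the bond between the benzylic CH2 (chain C1) and the ring carbon next to the ring C–OH, together with the C2–C3 bond at the acetoxy carbon. The key step exploits the chain C1–C2 unit between the benzene ring and the undecyl chain: it is a vinyl group in disguise, and the C2–O bond is a C–B bond. A palladium-catalysed enantioselective conjunctive cross-coupling joins vinylboronic acid pinacol ester, undecylmagnesium bromide and 2,5-bis(benzyloxy)-1-bromo-3-methoxybenzene in one operation. It forges the aryl–CH2 bond, the C2–undecyl bond and the C2 stereocentre; oxidation in the same flask gives the carbinol. The aryl bromide comes from 5-bromovanillin; acetylation and hydrogenolysis finish the route.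

Key step: step 3

Assumption: undecylmagnesium bromide is used as the commercial solution in diethyl ether. Of the two commercial antipodes of the MandyPhos ligand, the one that delivers the (R) configuration at C2 is used; the sense of induction is to be confirmed on alcohol 9 by MTPA ester analysis.

**Step 1**
Reactants: 1 5-bromovanillin (3-bromo-4-hydroxy-5-methoxybenzaldehyde)
Product: 3 2-bromo-6-methoxybenzene-1,4-diol, via aryl formate 2 (not isolated)
Conditions: H2O2 (30% aq), NaOH, THF/H2O, 0 °C to rt, N2; then HCl, Na2S2O4 wash
Reagents that add atoms: hydrogen peroxide, OO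
Why: Dakin oxidation, in which hydroperoxide adds to the aldehyde, the electron-rich para-hydroxyaryl group migrates to oxygen and the formate 2 is saponified in the same flask.

**Step 2**
Reactants: 3 2-bromo-6-methoxybenzene-1,4-diol
Product: 4 2,5-bis(benzyloxy)-1-bromo-3-methoxybenzene
Conditions: BnBr (2.4 equiv), K2CO3, DMF (degassed), rt to 50 °C, N2
Reagents that add atoms: benzyl bromide, BrCc1ccccc1
Why: Williamson ether synthesis, in which both phenoxides are alkylated by the reactive benzylic bromide while exclusion of air keeps the hydroquinone from oxidising.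

**Step 3**
Reactants: 4 2,5-bis(benzyloxy)-1-bromo-3-methoxybenzene; 5 vinylboronic acid pinacol ester; 6 undecylmagnesium bromide
Product: 9 (R)-1-[2,5-bis(benzyloxy)-3-methoxyphenyl]tridecan-2-ol, via vinyl boronate ate complex 7 (not isolated), via secondary pinacol boronic ester 8 (not isolated)
Conditions: 5 + 6, THF, 0 °C to rt; NaOTf, Pd(OAc)2 (cat.), MandyPhos (cat.; 1,1′-bis[bis(4-methoxy-3,5-dimethylphenyl)phosphino]-2,2′-bis[α-(dimethylamino)benzyl]ferrocene, one enantiomer), 4, THF, 60 °C; then NaOH aq, H2O2, 0 °C to rt
Reagents that add atoms: hydrogen peroxide, OO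
Why: Palladium-catalysed enantioselective conjunctive cross-coupling followed by stereoretentive boronate oxidation: the Grignard reagent 6 adds to the empty p-orbital of boron in 5 to give the four-coordinate vinyl boronate 7, while zerovalent palladium inserts into the C–Br bond of 4 and NaOTf strips bromide to leave a cationic divalent arylpalladium species. This electrophile binds the vinyl π-bond of 7 and triggers a 1,2-metallate shift of the undecyl group from boron to the α-carbon with simultaneous Pd–C bonding at the terminal carbon (anti across the alkene), and reductive elimination then forms the aryl–CH2 bond to give 8. The closest known reaction type is the conjunctive coupling of Grignard-derived vinylboron ate complexes with aryl halides or triflates, which is established for alkyl migrating groups. No ring is closed. The single new stereocentre (C2) is set by catalyst control, the C2-symmetric MandyPhos ligand selecting the enantiotopic face of the vinyl group to which palladium binds, and the later boron-to-oxygen migration with alkaline H2O2 proceeds with retention. The step needs chemoselectivity for the metallate shift over direct Suzuki-type transmetalation and over β-hydride elimination, which the wide-bite-angle bisphosphine and the halide-free cationic palladium secure, and only the undecyl group can migrate because the pinacolato oxygens are non-migrating ligands.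

**Step 4**
Reactants: 9 (R)-1-[2,5-bis(benzyloxy)-3-methoxyphenyl]tridecan-2-ol
Product: 10 (R)-1-[2,5-bis(benzyloxy)-3-methoxyphenyl]tridecan-2-yl acetate
Conditions: Ac2O, pyridine, DMAP (cat.), CH2Cl2, 0 °C to rt
Reagents that add atoms: acetic anhydride, CC(=O)OC(C)=O
Why: DMAP-catalysed O-acylation of a secondary alcohol, which breaks no bond at the stereocentre and so keeps the (R) configuration.

**Step 5**
Reactants: 10 (R)-1-[2,5-bis(benzyloxy)-3-methoxyphenyl]tridecan-2-yl acetate
Product: 11 (R)-1-(2,5-dihydroxy-3-methoxyphenyl)tridecan-2-yl acetate
Conditions: H2 (1 atm), Pd/C (palladium on carbon, 10 wt%), EtOAc (degassed), rt; filtration and concentration under argon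
Reagents that add atoms: none
Why: Heterogeneous catalytic hydrogenolysis of the two benzyl aryl ethers, to which the secondary acetate, the aryl methyl ether and the homobenzylic C–O bond are inert, so the stereocentre is untouched.

**Compound list**

1 | 5-bromovanillin (3-bromo-4-hydroxy-5-methoxybenzaldehyde) | O=Cc1cc(Br)c(O)c(OC)c1 | starting material
2 | 3-bromo-4-hydroxy-5-methoxyphenyl formate | O=COc1cc(Br)c(O)c(OC)c1 | intermediate (not isolated)
3 | 2-bromo-6-methoxybenzene-1,4-diol | Oc1cc(Br)c(O)c(OC)c1 | intermediate
4 | 2,5-bis(benzyloxy)-1-bromo-3-methoxybenzene | COc1cc(OCc2ccccc2)cc(Br)c1OCc1ccccc1 | intermediate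
5 | vinylboronic acid pinacol ester (4,4,5,5-tetramethyl-2-vinyl-1,3,2-dioxaborolane) | C=CB1OC(C)(C)C(C)(C)O1 | starting material
6 | undecylmagnesium bromide | CCCCCCCCCCC[Mg]Br | starting material
7 | sodium undecyl(vinyl)(pinacolato)borate (ate complex; bromomagnesium salt before exchange with NaOTf) | CCCCCCCCCCC[B-]1(C=C)OC(C)(C)C(C)(C)O1.[Na+] | intermediate (not isolated)
8 | (R)-2-{1-[2,5-bis(benzyloxy)-3-methoxyphenyl]tridecan-2-yl}-4,4,5,5-tetramethyl-1,3,2-dioxaborolane | CCCCCCCCCCC[C@H](Cc1cc(OCc2ccccc2)cc(OC)c1OCc1ccccc1)B1OC(C)(C)C(C)(C)O1 | intermediate (not isolated)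
9 | (R)-1-[2,5-bis(benzyloxy)-3-methoxyphenyl]tridecan-2-ol | CCCCCCCCCCC[C@H](Cc1cc(OCc2ccccc2)cc(OC)c1OCc1ccccc1)O | intermediate
10 | (R)-1-[2,5-bis(benzyloxy)-3-methoxyphenyl]tridecan-2-yl acetate | CCCCCCCCCCC[C@H](Cc1cc(OCc2ccccc2)cc(OC)c1OCc1ccccc1)OC(C)=O | intermediate
11 | (R)-1-(2,5-dihydroxy-3-methoxyphenyl)tridecan-2-yl acetate | CCCCCCCCCCC[C@H](Cc1cc(O)cc(OC)c1O)OC(C)=O | target

**Step count and risks**

Total step count: 5. Longest linear sequence: 5 steps (1 → 3 → 4 → 9 → 10 → 11).

Steps most likely to fail:

1. **Step 3.** Oxidative addition of the electron-rich, ortho-alkoxy aryl bromide may be slow, direct Suzuki-type transmetalation may compete with the metallate shift, and enantiofacial selection may be insufficient. The fallback sets out from 4 and comes back at 9. (R)-Epichlorohydrin is opened at its unsubstituted epoxide carbon by decylmagnesium bromide with CuI (cat.) in THF at −40 °C to give (R)-1-chlorotridecan-2-ol F1. NaOH closes this to (R)-1,2-epoxytridecane F2, the stereocentre coming from the chiral pool and never being touched. Bromide 4 is converted with n-BuLi in THF at −78 °C into [2,5-bis(benzyloxy)-3-methoxyphenyl]lithium F3. In the presence of BF3·OEt2, F3 opens F2 at the terminal carbon to give 9, forming the same aryl–CH2 bond.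

2. **Step 5.** The electron-rich hydroquinone may oxidise in air during isolation, and cleavage of the hindered benzyl ether between the chain and the methoxy group may be incomplete. The fallback sets out from 10 and comes back at 11. The benzyl ethers are removed without hydrogen by BCl3 and pentamethylbenzene in CH2Cl2 at −78 °C. The crude hydroquinone is oxidised on purpose with Ag2O to the bench-stable (R)-1-(5-methoxy-3,6-dioxocyclohexa-1,4-dien-1-yl)tridecan-2-yl acetate F4, which is purified by chromatography. Reduction with aqueous Na2S2O4 in EtOAc/H2O immediately before use should then give 11.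

3. **Step 1.** Excess peroxide or air under basic conditions may over-oxidise the free hydroquinone to the quinone and to ring-degradation products. The fallback sets out from 1 and comes back at 4, without ever liberating the free hydroquinone. Benzylation of 1 (BnBr, K2CO3, DMF) gives 4-(benzyloxy)-3-bromo-5-methoxybenzaldehyde F5. Baeyer–Villiger oxidation with mCPBA in CH2Cl2 gives 4-(benzyloxy)-3-bromo-5-methoxyphenyl formate F6. Methanolysis (K2CO3, MeOH) gives 4-(benzyloxy)-3-bromo-5-methoxyphenol F7, and a second benzylation (BnBr, K2CO3, DMF) gives 4.

**Further compounds**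

F1 | step 3 | (R)-1-chlorotridecan-2-ol | CCCCCCCCCCC[C@H](CCl)O
F2 | step 3 | (R)-1,2-epoxytridecane ((R)-2-undecyloxirane) | CCCCCCCCCCC[C@@H]1CO1
F3 | step 3 | [2,5-bis(benzyloxy)-3-methoxyphenyl]lithium | [Li]c1cc(OCc2ccccc2)cc(OC)c1OCc1ccccc1
F4 | step 5 | (R)-1-(5-methoxy-3,6-dioxocyclohexa-1,4-dien-1-yl)tridecan-2-yl acetate | CCCCCCCCCCC[C@H](CC1=CC(=O)C=C(OC)C1=O)OC(C)=O
F5 | step 1 | 4-(benzyloxy)-3-bromo-5-methoxybenzaldehyde | O=Cc1cc(Br)c(OCc2ccccc2)c(OC)c1
F6 | step 1 | 4-(benzyloxy)-3-bromo-5-methoxyphenyl formate | O=COc1cc(Br)c(OCc2ccccc2)c(OC)c1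
F7 | step 1 | 4-(benzyloxy)-3-bromo-5-methoxyphenol | Oc1cc(Br)c(OCc2ccccc2)c(OC)c1
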